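**Retrosynthetic overview**
- The last C–C bond made is C5 of ring B to the alkyne carbon, by Sonogashira coupling of a 5'-bromobithiophene with but-3-yn-1-yl 3-methylbutanoate (from but-3-yn-1-ol and 3-methylbutanoyl chloride).
- The 3-methylbut-2-enoate on the thenylic oxygen comes from acylation of the alcohol, which comes from reduction of an ethyl ester at C2 of ring A.
- The strategy rests on ring A being a thiophene substituted only at C2 (one oxygenated carbon) and C5 (ring B), with C3–H and C4–H. It is cut at S1–C5 and C2–C3 into ethyl sulfanylacetate and a β-chloroacrolein whose β-carbon carries ring B.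
- The chloroacrolein comes from 2-acetyl-5-bromothiophene by Vilsmeier chloroformylation. Ring B is bought, ring A is the only ring built, and the bromine on ring B is kept as the handle for the last step.

Key step: step 2

Remark on the chemistry: the target has no stereocentre, and the double bond of the 3-methylbut-2-enoate carries two methyl groups on one carbon, so no configuration has to be set. 3-Methylbutanoyl chloride is taken as a further commercial starting material for the isovalerate.

**Route**

Step 1
Reactants: 1 2-acetyl-5-bromothiophene
Product: 3 (Z)-3-(5-bromothiophen-2-yl)-3-chloroprop-2-enal, via iminium salt 2 (not isolated)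
Conditions: POCl3, DMF, 0 °C then 60 °C; ice, aq NaOAc
Reagents that add atoms: DMF CN(C)C=O; POCl3 O=P(Cl)(Cl)Cl; water O
Why: Vilsmeier–Haack (Arnold) chloroformylation, in which the enol of the methyl ketone is C-formylated by the chloroiminium ion from DMF and POCl3, the enaminone oxygen is activated and exchanged for chloride to give iminium 2, and aqueous work-up hydrolyses 2 to the enal with the Z geometry (chlorine cis to the formyl group) favoured, while the bromine blocks the only ring position reactive enough for ring formylation.

Step 2
Reactants: 3 (Z)-3-(5-bromothiophen-2-yl)-3-chloroprop-2-enal; 4 ethyl sulfanylacetate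
Product: 7 ethyl 5'-bromo-2,2'-bithiophene-5-carboxylate, via vinyl sulfide 5 (not isolated), via hydroxydihydrothiophene 6 (not isolated)
Conditions: NaOEt, anhydrous EtOH, 0 °C to rt, then brief reflux
Reagents that add atoms: none
Why: Ethoxide converts 4 into its thiolate, which adds to the chlorine-bearing β-carbon of enal 3 and expels chloride (addition–elimination, vinylic substitution) to give sulfide 5, forming the S1–C5 bond of ring A. Ethoxide then removes a proton from the methylene flanked by sulfur and the ester, and this carbanion attacks the aldehyde carbon in a 5-exo-trig intramolecular aldol closure (C2–C3 bond) to give 6, which loses water by E1cB elimination, driven by aromatisation, to give 7. The closest known reaction type is the Fiesselmann-type synthesis of 5-arylthiophene-2-carboxylates from β-chlorovinyl aldehydes and sulfanylacetate esters. No stereocentre survives: the two sp3 centres of 6 are erased on dehydration, and any E isomer of 3 converges because the thiolate adduct can rotate before chloride leaves. The step needs regioselectivity and chemoselectivity: sulfur can enter only at the carbon carrying chloride and the only acidic C–H lies beside the ester, so only the 2,5-disubstituted ring can form, while the unactivated C–Br bond of ring B should not be attacked by thiolate or ethoxide under these conditions. Matching the ethyl ester to NaOEt in ethanol makes ester exchange invisible.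

Step 3
Reactants: 7 ethyl 5'-bromo-2,2'-bithiophene-5-carboxylate
Product: 9 (5'-bromo-2,2'-bithiophen-5-yl)methanol, via aldehyde 8 (not isolated)
Conditions: iBu2AlH, CH2Cl2, −78 to 0 °C; then H2O, aq NaOH
Reagents that add atoms: none
Why: Hydride reduction of an aryl ester with iBu2AlH, which passes through aldehyde 8 and ends at the primary alcohol; at low temperature the thienyl C–Br bond should stay untouched, and the basic work-up avoids acid that could ionise the electron-rich thenylic alcohol.

Step 4
Reactants: 9 (5'-bromo-2,2'-bithiophen-5-yl)methanol; 10 3-methylbut-2-enoyl chloride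
Product: 11 (5'-bromo-2,2'-bithiophen-5-yl)methyl 3-methylbut-2-enoate
Conditions: pyridine, CH2Cl2, 0 °C to rt
Reagents that add atoms: none
Why: Esterification of a primary alcohol by acyl substitution on an acid chloride; pyridine is chosen as a weak base so that the acid chloride is not deprotonated at its γ-methyl groups to a vinylketene, which would deliver the deconjugated 3-methylbut-3-enoate.

Step 5
Reactants: 12 but-3-yn-1-ol; 13 3-methylbutanoyl chloride
Product: 14 but-3-yn-1-yl 3-methylbutanoate
Conditions: Et3N, DMAP (cat.), CH2Cl2, 0 °C to rt
Reagents that add atoms: none
Why: DMAP-catalysed acylation of a primary alcohol with an acid chloride, to which the terminal alkyne is inert.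

Step 6
Reactants: 11 (5'-bromo-2,2'-bithiophen-5-yl)methyl 3-methylbut-2-enoate; 14 but-3-yn-1-yl 3-methylbutanoate
Product: 15 [5'-(4-{[3-methylbutanoyl]oxy}but-1-yn-1-yl)-2,2'-bithiophen-5-yl]methyl 3-methylbut-2-enoate (target)
Conditions: Pd(PPh3)2Cl2 (cat.), CuI (cat.), Et3N, THF, degassed, 50 °C
Reagents that add atoms: none
Why: Sonogashira coupling, in which zerovalent palladium formed in situ from Pd(PPh3)2Cl2 inserts into the thienyl C–Br bond, the copper acetylide formed from 14, CuI and Et3N transmetalates, and reductive elimination forms the C(sp2)–C(sp) bond; both esters and the trisubstituted enoate should tolerate the tertiary amine.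

**Compound list**

1 | 2-acetyl-5-bromothiophene | CC(=O)c1ccc(Br)s1 | starting material
2 | (Z)-N-[3-(5-bromothiophen-2-yl)-3-chloroprop-2-en-1-ylidene]-N-methylmethanaminium chloride | C[N+](C)=C/C=C(\Cl)c1ccc(Br)s1.[Cl-] | intermediate (not isolated)
3 | (Z)-3-(5-bromothiophen-2-yl)-3-chloroprop-2-enal | O=C/C=C(\Cl)c1ccc(Br)s1 | intermediate
4 | ethyl sulfanylacetate | CCOC(=O)CS | starting material
5 | ethyl 2-{[(Z)-1-(5-bromothiophen-2-yl)-3-oxoprop-1-en-1-yl]sulfanyl}acetate | O=C/C=C(\SCC(=O)OCC)c1ccc(Br)s1 | intermediate (not isolated)
6 | ethyl 5-(5-bromothiophen-2-yl)-3-hydroxy-2,3-dihydrothiophene-2-carboxylate (transient, racemic mixture of diastereomers, configuration not defined) | CCOC(=O)C1SC(=CC1O)c1ccc(Br)s1 | intermediate (not isolated)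
7 | ethyl 5'-bromo-2,2'-bithiophene-5-carboxylate | CCOC(=O)c1ccc(-c2ccc(Br)s2)s1 | intermediate
8 | 5'-bromo-2,2'-bithiophene-5-carbaldehyde | O=Cc1ccc(-c2ccc(Br)s2)s1 | intermediate (not isolated)
9 | (5'-bromo-2,2'-bithiophen-5-yl)methanol | OCc1ccc(-c2ccc(Br)s2)s1 | intermediate
10 | 3-methylbut-2-enoyl chloride | CC(C)=CC(=O)Cl | starting material
11 | (5'-bromo-2,2'-bithiophen-5-yl)methyl 3-methylbut-2-enoate | CC(C)=CC(=O)OCc1ccc(-c2ccc(Br)s2)s1 | intermediate
12 | but-3-yn-1-ol | C#CCCO | starting material
13 | 3-methylbutanoyl chloride | CC(C)CC(=O)Cl | starting material
14 | but-3-yn-1-yl 3-methylbutanoate | CC(C)CC(=O)OCCC#C | intermediate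
15 | [5'-(4-{[3-methylbutanoyl]oxy}but-1-yn-1-yl)-2,2'-bithiophen-5-yl]methyl 3-methylbut-2-enoate | CC(C)=CC(=O)OCc1ccc(-c2ccc(C#CCCOC(=O)CC(C)C)s2)s1 | target

**Step count**

Total: 6 steps. Longest linear sequence: 5 steps (steps 1, 2, 3, 4, 6); step 5 prepares the alkyne fragment in parallel.

**Steps most likely to fail, with fallbacks**

1. Step 2 (ring A annulation). The sequence may stall after the vinylic substitution if the aldol closure or dehydration is slow. The free thiolate may also add to the aldehyde or add twice to the enal, or be lost by oxidation to the disulfide. The sensitive chloroenal may decompose in ethoxide before it is captured, and hydroxide released on dehydration may saponify part of the ester.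
 Fallback: sulfur and the C2 carbon are attached in the reverse order. Setting out from 3, Na2S·9H2O in DMF should displace the vinylic chloride to give sodium (Z)-1-(5-bromothiophen-2-yl)-3-oxoprop-1-ene-1-thiolate F1. Ethyl bromoacetate added to the same flask should S-alkylate F1 to sulfide 5, and K2CO3 should then bring about the aldol closure through 6 and dehydration, coming back to the route at 7. No free sulfanylacetate thiolate meets the aldehyde and no ethoxide is present.

2. Step 4 (3-methylbut-2-enoate formation). The acid chloride may be deprotonated at a γ-methyl group to a vinylketene, so that the double bond moves out of conjugation in the ester. The hydrogen chloride formed may also ionise the electron-rich thenylic alcohol, leading to substitution or oligomerisation.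
 Fallback: the alcohol is activated instead of the acid. Setting out from 9, a Mitsunobu esterification with 3-methylbut-2-enoic acid, PPh3 and DIAD in THF at 0 °C should give 11 directly by carboxylate displacement at the thenylic carbon, coming back to the route at 11. No ketene can form, and no compound outside the list is made (F0).

3. Step 6 (alkynylation). The alkyne ester may be consumed by copper-mediated oxidative homocoupling while oxidative addition into the electron-rich bithienyl bromide is slow. The nonpolar diyne diester and unreacted bromide would then be hard to separate from the nonpolar target.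
 Fallback: the order of coupling and acylation is changed. Setting out from 11, coupling with an excess of but-3-yn-1-ol 12 under Pd(PPh3)2Cl2, CuI and Et3N should give [5'-(4-hydroxybut-1-yn-1-yl)-2,2'-bithiophen-5-yl]methyl 3-methylbut-2-enoate F2. This polar alcohol separates easily from unreacted 11 and from the diol formed by homocoupling. Acylation of F2 with 13 and pyridine in CH2Cl2 then comes back to the route at 15.

**Further compounds**

F1 | step 2 | sodium (Z)-1-(5-bromothiophen-2-yl)-3-oxoprop-1-ene-1-thiolate | O=C/C=C(\[S-])c1ccc(Br)s1.[Na+]
F0 | step 4 | none | none
F2 | step 6 | [5'-(4-hydroxybut-1-yn-1-yl)-2,2'-bithiophen-5-yl]methyl 3-methylbut-2-enoate | CC(C)=CC(=O)OCc1ccc(-c2ccc(C#CCCO)s2)s1
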